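# Proposed total synthesis of broussoflavonol C by twofold benzylic Suzuki coupling

## Analysis of the target

Broussoflavonol C (24) is a flavonol, a 3-hydroxy-4H-chromen-4-one (rings A and C) with an aryl ring B on C2. It has no stereocentre, so the problem is one of constitution only. Ring A carries hydroxyls on C5 and C7 and a 1,1-dimethylallyl (2-methylbut-3-en-2-yl) group on C8, a quaternary benzylic carbon lodged between O7 and the ring oxygen on C8a. Ring B is pentasubstituted: C1' bears C2 of the pyranone, C2' and C3' each bear a linear prenyl group, C4' and C5' form a catechol, and only C6' bears hydrogen. The sensitive groups are the five phenolic or enolic hydroxyls (air oxidation in base, above all at the catechol) and three alkenes, which exclude electrophilic oxidants, hydrogenation and strong acid; in acid the C3' prenyl group can close onto O4' to a chroman and the C8 side chain onto O7 to a dihydrofuran. The difficulty has three parts: two neighbouring linear prenyl groups at defined positions beside a catechol, the placement of the quaternary carbon on C8 and not on C6, and an oxidation at C3 that must leave every alkene alone. The strategy rests on one feature: each prenyl group of ring B contains a benzylic sp3–sp2 bond (C2'–CH2–CH= and C3'–CH2–CH=). Cut there, the two benzylic carbons are the methyl groups of an ortho-xylene, and the rest of each chain is a 2-methylprop-1-enyl unit whose double bond already exists.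

## Retrosynthetic reasoning

**24 to 23 (protecting groups).** The phenols on C5, C7, C4' and C5' are carried as methoxymethyl ethers in 23. These acetals survive the strong base and the basic oxidant of the two preceding steps and leave under mild acid. The C3 hydroxyl needs no protection because it is created in the step that forms 23.

**23 to 21 (ring C).** The O1–C2 bond and the C3–O bond are cut, which opens ring C to the 2'-hydroxychalcone 21. The forward reaction is an Algar–Flynn–Oyamada oxidative cyclisation. It is chosen because its oxidant is a nucleophile that attacks only the enone, so the three isolated alkenes are not at risk, and because ring closure and C3 oxygenation happen in one operation through 22.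

**21 to 20 and 14 (Cα=Cβ).** Cutting the enone double bond divides the molecule into the ring A ketone 20 and the ring B aldehyde 14, two pieces of similar size. The forward Claisen–Schmidt condensation needs only one free hydroxyl in 20, the one that will become O1.

**20 back to 15 and 16 (ring A).** The bond from C3 of the ketone (the later C8) to the quaternary carbon is cut as an aromatic Claisen rearrangement of the prenyl ether 17. In 17 the two ortho carbons are equivalent by symmetry and the para carbon carries the acetyl group, so the rearrangement to 19 has only one possible outcome. The price is that the two acetyl-flanked hydroxyls of 19 must then be told apart (19 to 20); the quaternary carbon beside one of them is expected to do this. Ether 17 comes from 15 and 16 by alkylation of the one hydroxyl that is not hydrogen-bonded.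

**14 back to 10 (functional group changes on ring B).** The aldehyde of 14 is taken back through alcohol 13 to the ester of 12, and the two acetals of 12 through catechol 11 to the pivalates of 10. The exchange is unavoidable: the acyl groups are needed up to and through the coupling, the acetals after it.

**10 to 8 and 9 (key disconnection).** Both ArCH2–CH bonds are cut at once, giving the ortho-bis(bromomethyl)arene 8 and two molecules of the alkenylboronate 9. The cut is made inside the chains and not at the ring, because an aryl–allyl coupling would pass through an allylmetal species and could give branched chains. Here the alkene is preformed, and the forward reaction only has to join an sp3 to an sp2 carbon twice.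

**8 back to 1 (ring B core).** The two C–Br bonds of 8 come from the methyl groups of 7 by radical bromination, for which the ring must be electron-poor; hence the pivalates and the ester. The ester of 7 replaces the bromine of 6 by carbonylation. The second catechol oxygen of 5 comes from a formyl group (3) by Dakin oxidation, and that formyl group enters at the only free ortho position of phenol 1. All six positions of ring B are therefore fixed by the substitution pattern of purchased 1.

## Alternatives that were turned down

**Alternative 1: Danheiser benzannulation of ring A.**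
- Disconnection: ring A is taken apart at C8–C8a and C6–C7, so that the quaternary carbon arrives on an alkyne.
- Forward key step: 3-ethoxycyclobut-2-en-1-one A1 opens thermally to a vinylketene, which adds to the siloxyalkyne A2. The vinylcyclobutenone then undergoes 4π opening and 6π closure to 5-ethoxy-2-(2-methylbut-3-en-2-yl)-3-(triisopropylsilyloxy)phenol A3.
- For: the three oxygens of ring A emerge chemically distinct, with the quaternary carbon already between the free hydroxyl and the silyl ether. On this point it is stronger than the chosen route, which selects the free hydroxyl of 20 by sterics in step 13 and heats a polyphenol to about 190 °C in step 12.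
- Against: A2 is not purchasable, and its quaternary propargylic carbon and ynol ether must be built over several steps. A3 still lacks the acetyl group. The ethyl ether that ends on O5 would need a Lewis-acid dealkylation late, with prenyl groups present. The harder ring, ring B, is not addressed at all.
- Comparison: the chosen strategy spends its key step where no building block can be bought and reaches 20 in three steps from 15. The benzannulation would put more steps into the easier ring.

**Alternative 2: alkoxyfuran Diels–Alder benzannulation of ring B.**
- Disconnection: ring B is cut at C1'–C2' and C5'–C6' into a furan and an alkyne.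
- Forward key step: [4+2] cycloaddition of 4-(methoxymethoxy)-2,3-bis(3-methylbut-2-enyl)furan A4 with ethyl propiolate A5. The electron-rich furan carbon beside the alkoxy group bonds to the alkyne CH, and the 7-oxanorbornadiene opens at the C–O bond backed by the alkoxy group to give phenol A6.
- For: all five substituents of ring B are set in one step, and the two oxygens come out differentiated, one already as the acetal. The radical bromination and the pivalate–acetal exchange (steps 5, 7 and 8) would not be needed, so after ring formation this route is the shorter one.
- Against: A4 is a tetrasubstituted 3-alkoxyfuran that is sensitive to acid and air. Making it means placing two neighbouring prenyl groups on a far less forgiving ring, which is the same problem moved earlier. The cycloaddition must occur at a prenyl-bearing carbon, and the ring opening needs acid or heat beside an acetal and two trisubstituted alkenes.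
- Comparison: the chosen route takes the adjacency of the two chains from the methyl groups of purchased 1 and works with stable benzoates up to the coupling. It pays two protecting-group steps for that.

**Alternative 3: ring C closed at C4–C4a by Friedel–Crafts acylation.**
- Disconnection: the C4–C4a bond, with O1–C2 already in place.
- Forward key step: the Z acid A7 (from conjugate addition of a ring A phenol to a ring B arylpropiolate) is activated as a mixed anhydride and acylates the only free carbon ortho to the aryloxy oxygen, giving the tetra-O-allyl 3-deoxyflavone A8.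
- For: the ring oxygen is bound next to the quaternary carbon before the ring closes, so the 6- versus 8-substitution question cannot arise, and the aurone side path of chalcone oxidation does not exist. The allyl ethers could be removed with a palladium catalyst under neutral conditions. On these points it is stronger than the chosen route, which relies on site selection in step 13 and on acid in step 16.
- Against: A8 has no oxygen on C3. It would have to be introduced on a molecule with three side-chain alkenes and four allyl ethers, which excludes electrophilic epoxidation and leaves a longer metalation–borylation–oxidation sequence. The activation releases a strong acid beside two prenyl groups and two electron-rich rings. The hindered phenol must add to an ortho-substituted arylpropiolate, and only the Z adduct can cyclise. Ring B must still be made and then homologated.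
- Comparison: the chosen route forms the C3–O bond in the ring-forming step with a nucleophilic oxidant. Alternative 3 answers ring C, not ring B, and would add about four steps.

Key step: step 6

Assumption: the commercial monohydrate of 15 is dried before use, because water in step 11 would shift the alkylation from oxygen to carbon; 9 is taken as a purchased reagent.

## Route

Step 1
Reactants: 1 4-bromo-2,3-dimethylphenol
Product: 3 5-bromo-2-hydroxy-3,4-dimethylbenzaldehyde, via 4-bromo-6-(hydroxymethyl)-2,3-dimethylphenol 2 (not isolated)
Conditions: MgCl2, Et3N, (CH2O)n, MeCN, reflux; then aq. HCl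
Reagents that add atoms: paraformaldehyde (as formaldehyde), C=O
Why: Magnesium-mediated ortho-formylation of a phenol (Casnati–Skattebøl reaction): the magnesium phenoxide delivers formaldehyde to the only free ortho carbon (the other carries a methyl group, the para carbon bromine) to give the salicyl alcohol salt 2, which a second formaldehyde oxidises to the aldehyde by hydride transfer.

Step 2
Reactants: 3 5-bromo-2-hydroxy-3,4-dimethylbenzaldehyde
Product: 5 5-bromo-3,4-dimethylbenzene-1,2-diol, via 5-bromo-2-hydroxy-3,4-dimethylphenyl formate 4 (not isolated)
Conditions: H2O2 (30% aq.), NaOH (aq.), THF, 0 °C to rt, argon; then aq. HCl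
Reagents that add atoms: hydrogen peroxide, OO
Why: Dakin oxidation: hydroperoxide adds to the aldehyde, the electron-rich ortho-phenoxide ring migrates to oxygen and the aryl formate 4 is hydrolysed in the same basic medium; the catechol should be acylated promptly because it is air-sensitive.

Step 3
Reactants: 5 5-bromo-3,4-dimethylbenzene-1,2-diol
Product: 6 5-bromo-3,4-dimethyl-1,2-phenylene bis(2,2-dimethylpropanoate)
Conditions: t-BuCOCl, Et3N, DMAP (cat.), CH2Cl2, 0 °C to rt
Reagents that add atoms: pivaloyl chloride, CC(C)(C)C(=O)Cl
Why: Nucleophilic-catalysed O-acylation of both phenols; the bulky, electron-withdrawing pivalates make the ring inert to electrophilic and radical attack in step 5 and resist the bases of steps 4 and 6.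

Step 4
Reactants: 6 5-bromo-3,4-dimethyl-1,2-phenylene bis(2,2-dimethylpropanoate)
Product: 7 methyl 2,3-dimethyl-4,5-bis(pivaloyloxy)benzoate
Conditions: Pd(OAc)2 (cat.), Xantphos, CO (1 atm), MeOH (10 equiv), Et3N, toluene, 80 °C
Reagents that add atoms: carbon monoxide, [C-]#[O+]; methanol, CO
Why: Palladium-catalysed methoxycarbonylation of an aryl bromide: oxidative addition of zerovalent palladium, CO insertion and methanolysis of the acylpalladium; with only a few equivalents of methanol and Et3N as base the hindered aryl pivalates should not be cleaved.

Step 5
Reactants: 7 methyl 2,3-dimethyl-4,5-bis(pivaloyloxy)benzoate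
Product: 8 methyl 2,3-bis(bromomethyl)-4,5-bis(pivaloyloxy)benzoate
Conditions: NBS (2.2 equiv), AIBN (cat.), PhCF3, 85 °C
Reagents that add atoms: N-bromosuccinimide, O=C1CCC(=O)N1Br
Why: Wohl–Ziegler benzylic bromination: the two methyl groups are the only benzylic C–H positions, the acylated ring does not undergo electrophilic bromination, and the first bromine slows a second substitution at the same carbon.

Step 6
Reactants: 8 methyl 2,3-bis(bromomethyl)-4,5-bis(pivaloyloxy)benzoate; 9 2-methylprop-1-enylboronic acid pinacol ester
Product: 10 methyl 2,3-bis(3-methylbut-2-enyl)-4,5-bis(pivaloyloxy)benzoate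
Conditions: Pd(dppf)Cl2 (cat.), K3PO4, THF–H2O (10:1), 65 °C, degassed
Reagents that add atoms: none
Why: Zerovalent palladium, formed from Pd(dppf)Cl2 by the boronate, adds oxidatively to one benzylic C–Br bond of 8; phosphate and water activate 9, the 2-methylprop-1-enyl group is transferred to palladium and reductive elimination forms the ArCH2–CH=C(CH3)2 bond, after which the second C–Br bond passes through the same cycle. The closest known reaction type is the Suzuki–Miyaura coupling of benzylic bromides with alkenylboronic esters, including its twofold use on ortho-bis(bromomethyl)arenes. No ring is closed and no stereocentre is formed; two skeletal C–C bonds are made. The alkene is transferred through its sp2 carbon with the double bond already in place, so no allylmetal species exists and neither a branched chain nor a migrated double bond can arise; the benzylpalladium has no β-hydrogen on sp3 carbon, so β-hydride elimination is closed. Oxidative addition into benzylic C–Br is much faster than into the aryl C–O bonds of the pivalates or the ester, and the wide bite angle of dppf speeds reductive elimination. Because the cycle runs on palladium and not on a reducing metal, reductive 1,4-debromination to the ortho-quinodimethane should not compete. The pivalates keep both oxygens acylated, so no phenoxide can form beside a bromomethyl group, and K3PO4 with little water should leave them and the methyl ester intact.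

Step 7
Reactants: 10 methyl 2,3-bis(3-methylbut-2-enyl)-4,5-bis(pivaloyloxy)benzoate
Product: 11 methyl 4,5-dihydroxy-2,3-bis(3-methylbut-2-enyl)benzoate
Conditions: K2CO3, MeOH (degassed), rt, argon; then aq. NH4Cl
Reagents that add atoms: none
Why: Base-promoted transesterification: the aryl pivalates are activated esters and are methanolysed, while exchange at the methyl benzoate is degenerate; the prenyl groups are inert to carbonate.

Step 8
Reactants: 11 methyl 4,5-dihydroxy-2,3-bis(3-methylbut-2-enyl)benzoate
Product: 12 methyl 4,5-bis(methoxymethoxy)-2,3-bis(3-methylbut-2-enyl)benzoate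
Conditions: MOMCl, i-Pr2NEt, CH2Cl2, 0 °C to reflux
Reagents that add atoms: chloromethyl methyl ether, COCCl
Why: O-alkylation of both phenols to methoxymethyl acetals, which tolerate hydride, KOH and alkaline peroxide in steps 9, 14 and 15; excess reagent and warming cover the hydroxyl flanked by the prenyl group.

Step 9
Reactants: 12 methyl 4,5-bis(methoxymethoxy)-2,3-bis(3-methylbut-2-enyl)benzoate
Product: 13 [4,5-bis(methoxymethoxy)-2,3-bis(3-methylbut-2-enyl)phenyl]methanol
Conditions: LiAlH4, THF, 0 °C; then H2O, aq. NaOH
Reagents that add atoms: none
Why: Hydride reduction of the ester to the primary benzylic alcohol; acetals and isolated alkenes do not react.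

Step 10
Reactants: 13 [4,5-bis(methoxymethoxy)-2,3-bis(3-methylbut-2-enyl)phenyl]methanol
Product: 14 4,5-bis(methoxymethoxy)-2,3-bis(3-methylbut-2-enyl)benzaldehyde
Conditions: MnO2 (activated, excess), CH2Cl2, rt
Reagents that add atoms: none
Why: Heterogeneous oxidation that is selective for benzylic alcohols and stops at the aldehyde; the prenyl alkenes and their allylic C–H bonds are untouched.

Step 11
Reactants: 15 2,4,6-trihydroxyacetophenone; 16 prenyl bromide
Product: 17 1-[2,6-dihydroxy-4-(3-methylbut-2-enyloxy)phenyl]ethanone
Conditions: K2CO3 (1.1 equiv), acetone (dry), rt to 45 °C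
Reagents that add atoms: none
Why: Williamson ether synthesis: the 4-hydroxyl, para to the acetyl group and the only one not hydrogen-bonded to it, is the most acidic and most accessible, and one equivalent of 16 under dry aprotic conditions should alkylate oxygen there and not the ring carbons.

Step 12
Reactants: 17 1-[2,6-dihydroxy-4-(3-methylbut-2-enyloxy)phenyl]ethanone
Product: 19 1-[2,4,6-trihydroxy-3-(2-methylbut-3-en-2-yl)phenyl]ethanone, via 4-acetyl-3,5-dihydroxy-6-(2-methylbut-3-en-2-yl)cyclohexa-2,4-dien-1-one 18 (not isolated)
Conditions: N,N-diethylaniline, 190 °C, argon, sealed tube, short reaction time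
Reagents that add atoms: none
Why: Aromatic Claisen rearrangement: the [3,3] shift delivers the allyl unit through its tertiary terminus to the ortho carbon (dienone 18), which enolises to 19; the two ortho carbons of 17 are equivalent and the para carbon bears the acetyl group, so a further Cope shift cannot end in a phenol and only the ortho 1,1-dimethylallyl product can form.

Step 13
Reactants: 19 1-[2,4,6-trihydroxy-3-(2-methylbut-3-en-2-yl)phenyl]ethanone
Product: 20 1-[2-hydroxy-4,6-bis(methoxymethoxy)-3-(2-methylbut-3-en-2-yl)phenyl]ethanone
Conditions: MOMCl (2.2 equiv), i-Pr2NEt, CH2Cl2, 0 °C to rt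
Reagents that add atoms: chloromethyl methyl ether, COCCl
Why: Site-selective acetal formation: the 4-hydroxyl is unchelated and most acidic and the 6-hydroxyl is flanked only by hydrogen and the acetyl group, whereas the 2-hydroxyl lies between the quaternary carbon and the carbonyl to which it is hydrogen-bonded, and should remain free as the last chelated hydroxyl of such ketones usually does.

Step 14
Reactants: 20 1-[2-hydroxy-4,6-bis(methoxymethoxy)-3-(2-methylbut-3-en-2-yl)phenyl]ethanone; 14 4,5-bis(methoxymethoxy)-2,3-bis(3-methylbut-2-enyl)benzaldehyde
Product: 21 (E)-1-[2-hydroxy-4,6-bis(methoxymethoxy)-3-(2-methylbut-3-en-2-yl)phenyl]-3-[4,5-bis(methoxymethoxy)-2,3-bis(3-methylbut-2-enyl)phenyl]prop-2-en-1-one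
Conditions: KOH (excess), EtOH–THF, rt
Reagents that add atoms: none
Why: Claisen–Schmidt condensation: the methyl ketone enolate adds to the non-enolisable aldehyde and the aldol eliminates by the E1cB path to the conjugated E enone, the thermodynamic isomer; acetals and alkenes are stable to hydroxide.

Step 15
Reactants: 21 (E)-1-[2-hydroxy-4,6-bis(methoxymethoxy)-3-(2-methylbut-3-en-2-yl)phenyl]-3-[4,5-bis(methoxymethoxy)-2,3-bis(3-methylbut-2-enyl)phenyl]prop-2-en-1-one
Product: 23 3-hydroxy-5,7-bis(methoxymethoxy)-2-[4,5-bis(methoxymethoxy)-2,3-bis(3-methylbut-2-enyl)phenyl]-8-(2-methylbut-3-en-2-yl)-4H-chromen-4-one, via racemic trans-3-hydroxyflavanone 22 (not isolated)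
Conditions: H2O2 (30% aq.), NaOH (aq.), MeOH–THF, 0 °C to rt
Reagents that add atoms: hydrogen peroxide, OO
Why: Algar–Flynn–Oyamada reaction: the 2'-phenoxide closes 6-endo onto the enone β-carbon while Cα is hydroxylated by peroxide to give the trans dihydroflavonol 22, which the same medium dehydrogenates to the flavonol; hydroperoxide anion is nucleophilic and does not touch the three isolated alkenes, and the two transient stereocentres of 22 are lost on aromatisation.

Step 16
Reactants: 23 3-hydroxy-5,7-bis(methoxymethoxy)-2-[4,5-bis(methoxymethoxy)-2,3-bis(3-methylbut-2-enyl)phenyl]-8-(2-methylbut-3-en-2-yl)-4H-chromen-4-one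
Product: 24 broussoflavonol C, 2-[4,5-dihydroxy-2,3-bis(3-methylbut-2-enyl)phenyl]-3,5,7-trihydroxy-8-(2-methylbut-3-en-2-yl)-4H-chromen-4-one
Conditions: HCl (1 M aq.), MeOH–THF, 40 °C, argon
Reagents that add atoms: none
Why: Acid-catalysed acetal exchange with methanol frees the four phenols; dilute acid at moderate temperature should be mild enough that the alkenes are not protonated at a useful rate, and the chelated 5-O acetal goes first.

## Compound list

1 | 4-bromo-2,3-dimethylphenol | Cc1c(O)ccc(Br)c1C | starting material
2 | 4-bromo-6-(hydroxymethyl)-2,3-dimethylphenol (present as its magnesium salt) | Cc1c(O)c(CO)cc(Br)c1C | intermediate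
3 | 5-bromo-2-hydroxy-3,4-dimethylbenzaldehyde | Cc1c(O)c(C=O)cc(Br)c1C | intermediate
4 | 5-bromo-2-hydroxy-3,4-dimethylphenyl formate | Cc1c(O)c(OC=O)cc(Br)c1C | intermediate
5 | 5-bromo-3,4-dimethylbenzene-1,2-diol | Cc1c(O)c(O)cc(Br)c1C | intermediate
6 | 5-bromo-3,4-dimethyl-1,2-phenylene bis(2,2-dimethylpropanoate) | Cc1c(OC(=O)C(C)(C)C)c(OC(=O)C(C)(C)C)cc(Br)c1C | intermediate
7 | methyl 2,3-dimethyl-4,5-bis(pivaloyloxy)benzoate | COC(=O)c1cc(OC(=O)C(C)(C)C)c(OC(=O)C(C)(C)C)c(C)c1C | intermediate
8 | methyl 2,3-bis(bromomethyl)-4,5-bis(pivaloyloxy)benzoate | COC(=O)c1cc(OC(=O)C(C)(C)C)c(OC(=O)C(C)(C)C)c(CBr)c1CBr | intermediate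
9 | 2-methylprop-1-enylboronic acid pinacol ester (4,4,5,5-tetramethyl-2-(2-methylprop-1-enyl)-1,3,2-dioxaborolane) | CC(C)=CB1OC(C)(C)C(C)(C)O1 | starting material
10 | methyl 2,3-bis(3-methylbut-2-enyl)-4,5-bis(pivaloyloxy)benzoate | COC(=O)c1cc(OC(=O)C(C)(C)C)c(OC(=O)C(C)(C)C)c(CC=C(C)C)c1CC=C(C)C | intermediate
11 | methyl 4,5-dihydroxy-2,3-bis(3-methylbut-2-enyl)benzoate | COC(=O)c1cc(O)c(O)c(CC=C(C)C)c1CC=C(C)C | intermediate
12 | methyl 4,5-bis(methoxymethoxy)-2,3-bis(3-methylbut-2-enyl)benzoate | COC(=O)c1cc(OCOC)c(OCOC)c(CC=C(C)C)c1CC=C(C)C | intermediate
13 | [4,5-bis(methoxymethoxy)-2,3-bis(3-methylbut-2-enyl)phenyl]methanol | OCc1cc(OCOC)c(OCOC)c(CC=C(C)C)c1CC=C(C)C | intermediate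
14 | 4,5-bis(methoxymethoxy)-2,3-bis(3-methylbut-2-enyl)benzaldehyde | O=Cc1cc(OCOC)c(OCOC)c(CC=C(C)C)c1CC=C(C)C | intermediate
15 | 2,4,6-trihydroxyacetophenone | CC(=O)c1c(O)cc(O)cc1O | starting material
16 | prenyl bromide (1-bromo-3-methylbut-2-ene) | CC(C)=CCBr | starting material
17 | 1-[2,6-dihydroxy-4-(3-methylbut-2-enyloxy)phenyl]ethanone | CC(=O)c1c(O)cc(OCC=C(C)C)cc1O | intermediate
18 | 4-acetyl-3,5-dihydroxy-6-(2-methylbut-3-en-2-yl)cyclohexa-2,4-dien-1-one (racemic) | CC(=O)C1=C(O)C(C(C)(C)C=C)C(=O)C=C1O | intermediate
19 | 1-[2,4,6-trihydroxy-3-(2-methylbut-3-en-2-yl)phenyl]ethanone | CC(=O)c1c(O)cc(O)c(C(C)(C)C=C)c1O | intermediate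
20 | 1-[2-hydroxy-4,6-bis(methoxymethoxy)-3-(2-methylbut-3-en-2-yl)phenyl]ethanone | CC(=O)c1c(O)c(C(C)(C)C=C)c(OCOC)cc1OCOC | intermediate
21 | (E)-1-[2-hydroxy-4,6-bis(methoxymethoxy)-3-(2-methylbut-3-en-2-yl)phenyl]-3-[4,5-bis(methoxymethoxy)-2,3-bis(3-methylbut-2-enyl)phenyl]prop-2-en-1-one | C=CC(C)(C)c1c(OCOC)cc(OCOC)c(C(=O)/C=C/c2cc(OCOC)c(OCOC)c(CC=C(C)C)c2CC=C(C)C)c1O | intermediate
22 | (2R*,3R*)-3-hydroxy-5,7-bis(methoxymethoxy)-2-[4,5-bis(methoxymethoxy)-2,3-bis(3-methylbut-2-enyl)phenyl]-8-(2-methylbut-3-en-2-yl)chroman-4-one (racemic, trans; one enantiomer drawn) | CC(C)=CCc1c(CC=C(C)C)c(OCOC)c(OCOC)cc1[C@@H]2[C@H](C(=O)c3c(OCOC)cc(OCOC)c(C(C)(C)C=C)c3O2)O | intermediate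
23 | 3-hydroxy-5,7-bis(methoxymethoxy)-2-[4,5-bis(methoxymethoxy)-2,3-bis(3-methylbut-2-enyl)phenyl]-8-(2-methylbut-3-en-2-yl)-4H-chromen-4-one | C=CC(C)(C)c1c(OCOC)cc(OCOC)c2c(=O)c(O)c(-c3cc(OCOC)c(OCOC)c(CC=C(C)C)c3CC=C(C)C)oc12 | intermediate
24 | broussoflavonol C, 2-[4,5-dihydroxy-2,3-bis(3-methylbut-2-enyl)phenyl]-3,5,7-trihydroxy-8-(2-methylbut-3-en-2-yl)-4H-chromen-4-one | C=CC(C)(C)c1c(O)cc(O)c2c(=O)c(O)c(-c3cc(O)c(O)c(CC=C(C)C)c3CC=C(C)C)oc12 | target

## Step count and least certain steps

Total: 16 steps. Longest linear sequence: 13 steps (steps 1 to 10, then 14 to 16, from 1). The ring A branch (steps 11 to 13, from 15 and 16) joins at step 14.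

**Step 6 (key step).**
- Most likely failure: stalling after the first chain is attached, because the two benzylic positions are crowded and the catalyst decays. Protodeboronation of 9 could also use up the nucleophile. Base-driven loss is possible as well: hydrolysis of a benzylic bromide or of a pivalate, after which the bromomethyl group beside the ester can lactonise or a freed phenoxide can expel bromide.
- Fallback: from 8, a Stille coupling with tributyl(2-methylprop-1-enyl)stannane F1, made from 2-methylprop-1-enylmagnesium bromide and Bu3SnCl, with Pd2(dba)3 and tri(2-furyl)phosphine in THF at 60 °C. Transmetalation from tin needs neither base nor water, so the hydrolytic paths are shut; the same two bonds are formed and the route is rejoined at 10.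

**Step 15.**
- Most likely failure: diversion of the oxidation into the aurone manifold. The 6'-alkoxy group and the ortho-prenyl group of ring B twist the enone, which favours epoxidation followed by 5-exo opening over the 6-endo closure. The phenoxide beside the quaternary carbon is also hindered, and dehydrogenation of 22 may be incomplete.
- Fallback: from 21, close the ring first by oxa-Michael addition (NaOAc, EtOH, reflux) to the racemic flavanone, 5,7-bis(methoxymethoxy)-2-[4,5-bis(methoxymethoxy)-2,3-bis(3-methylbut-2-enyl)phenyl]-8-(2-methylbut-3-en-2-yl)chroman-4-one F2. Its lithium enolate (LiHMDS, THF, −78 °C) is hydroxylated with 2-(phenylsulfonyl)-3-phenyloxaziridine to give 22, this time isolated. Aqueous NaOH with H2O2 in MeOH then dehydrogenates 22, and the route is rejoined at 23. With the pyranone closed before oxidation, the five-membered path is no longer open.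

**Step 13 (and the thermal step 12 before it).**
- Most likely failure: poor site selection between the two acetyl-flanked hydroxyls, which would carry the side chain to C6 of the flavonol. In step 12, prolonged heating of a product with free hydroxyls on both sides of the new side chain may also lead to ene-type isomerisation or cyclisation.
- Fallback: from 17, cap one of the two equivalent chelated hydroxyls first (MOMCl, one equivalent, i-Pr2NEt) to give 1-[2-hydroxy-6-(methoxymethoxy)-4-(3-methylbut-2-enyloxy)phenyl]ethanone F3. Its Claisen rearrangement in N,N-diethylaniline should go to the carbon between the ether oxygen and the chelated hydroxyl, through bond fixation by the hydrogen-bonded chelate as in 4-allyloxy-2-hydroxyacetophenones. This gives 1-[2,4-dihydroxy-6-(methoxymethoxy)-3-(2-methylbut-3-en-2-yl)phenyl]ethanone F4; any regioisomer would have to be separated. Protection of the only unchelated hydroxyl of F4 rejoins the route at 20, so steps 12 and 13 are both replaced.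

**Step 5.**
- Most likely failure: statistical under- and over-bromination of two neighbouring methyl groups, leaving mixtures that are hard to separate before the key step.
- Fallback: from 7, brominate with a large excess of NBS until no methyl or bromomethyl group is left, aiming at methyl 2,3-bis(dibromomethyl)-4,5-bis(pivaloyloxy)benzoate F5. Then reduce each dibromomethyl group back by one bromine with diethyl phosphite and i-Pr2NEt in THF at 0 °C, a reduction that stops at the monobromide. The route is rejoined at 8.

**Step 16.**
- Most likely failure: acid-promoted cyclisation once the phenols are free (C3' prenyl onto O4', or the C8 side chain onto O7), and oxidation of the liberated catechol.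
- Fallback: from 23, acetal cleavage without Brønsted acid using TMSOTf and 2,2'-bipyridyl in CH2Cl2 at 0 °C to rt. The methoxymethyl groups are transferred to the bipyridine and the oxygens, including the free 3-hydroxyl, are silylated to the pentakis(trimethylsilyl) ether of broussoflavonol C F6. Addition of water hydrolyses the silyl ethers, and the route is rejoined at 24.

## Further compounds

F1 | step 6 | tributyl(2-methylprop-1-enyl)stannane | CCCC[Sn](CCCC)(CCCC)C=C(C)C
F2 | step 15 | 5,7-bis(methoxymethoxy)-2-[4,5-bis(methoxymethoxy)-2,3-bis(3-methylbut-2-enyl)phenyl]-8-(2-methylbut-3-en-2-yl)chroman-4-one (racemic) | C=CC(C)(C)c1c(OCOC)cc(OCOC)c2c1OC(c1cc(OCOC)c(OCOC)c(CC=C(C)C)c1CC=C(C)C)CC2=O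
F3 | step 13 | 1-[2-hydroxy-6-(methoxymethoxy)-4-(3-methylbut-2-enyloxy)phenyl]ethanone | CC(=O)c1c(O)cc(OCC=C(C)C)cc1OCOC
F4 | step 13 | 1-[2,4-dihydroxy-6-(methoxymethoxy)-3-(2-methylbut-3-en-2-yl)phenyl]ethanone | CC(=O)c1c(O)c(C(C)(C)C=C)c(O)cc1OCOC
F5 | step 5 | methyl 2,3-bis(dibromomethyl)-4,5-bis(pivaloyloxy)benzoate | COC(=O)c1cc(OC(=O)C(C)(C)C)c(OC(=O)C(C)(C)C)c(C(Br)Br)c1C(Br)Br
F6 | step 16 | 2-[2,3-bis(3-methylbut-2-enyl)-4,5-bis(trimethylsilyloxy)phenyl]-8-(2-methylbut-3-en-2-yl)-3,5,7-tris(trimethylsilyloxy)-4H-chromen-4-one | C=CC(C)(C)c1c(O[Si](C)(C)C)cc(O[Si](C)(C)C)c2c(=O)c(O[Si](C)(C)C)c(-c3cc(O[Si](C)(C)C)c(O[Si](C)(C)C)c(CC=C(C)C)c3CC=C(C)C)oc12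
A1 | alternative 1 | 3-ethoxycyclobut-2-en-1-one | CCOC1=CC(=O)C1
A2 | alternative 1 | [(3,3-dimethylpent-4-en-1-yn-1-yl)oxy]triisopropylsilane | C=CC(C)(C)C#CO[Si](C(C)C)(C(C)C)C(C)C
A3 | alternative 1 | 5-ethoxy-2-(2-methylbut-3-en-2-yl)-3-(triisopropylsilyloxy)phenol | CCOc1cc(O)c(C(C)(C)C=C)c(O[Si](C(C)C)(C(C)C)C(C)C)c1
A4 | alternative 2 | 4-(methoxymethoxy)-2,3-bis(3-methylbut-2-enyl)furan | COCOc1coc(CC=C(C)C)c1CC=C(C)C
A5 | alternative 2 | ethyl propiolate | C#CC(=O)OCC
A6 | alternative 2 | ethyl 5-hydroxy-4-(methoxymethoxy)-2,3-bis(3-methylbut-2-enyl)benzoate | CCOC(=O)c1cc(O)c(OCOC)c(CC=C(C)C)c1CC=C(C)C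
A7 | alternative 3 | (Z)-3-[3,5-bis(allyloxy)-2-(2-methylbut-3-en-2-yl)phenoxy]-3-[4,5-bis(allyloxy)-2,3-bis(3-methylbut-2-enyl)phenyl]prop-2-enoic acid | OC(=O)/C=C(\Oc1cc(OCC=C)cc(OCC=C)c1C(C)(C)C=C)c1cc(OCC=C)c(OCC=C)c(CC=C(C)C)c1CC=C(C)C
A8 | alternative 3 | 5,7-bis(allyloxy)-2-[4,5-bis(allyloxy)-2,3-bis(3-methylbut-2-enyl)phenyl]-8-(2-methylbut-3-en-2-yl)-4H-chromen-4-one | C=CC(C)(C)c1c(OCC=C)cc(OCC=C)c2c(=O)cc(-c3cc(OCC=C)c(OCC=C)c(CC=C(C)C)c3CC=C(C)C)oc12
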